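**Strategy.** The 1,2-dioxane ring is opened at O–C6. C6, the fully substituted peroxide carbon (CH3, C5, C7), is read as the Markovnikov end of an (E)-C6=C7 alkene, tethered through C5 to C4 of a preformed γ-lactone whose C3 carries a free hydroperoxide cis to that arm. Divalent mercury then closes the dioxane 6-exo: the cis-fused lactone templates a chair in which the mercury-bearing C7 sits equatorial, so C6 is set relative to C3/C4, and hydride demercuration leaves C7H2. C4 derives from (R)-lactic acid, C3 from a catalyst-controlled enal peroxidation, and the sensitive (E,E,E)-triene is attached last by Suzuki coupling.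

Key step: step 14

Remark: locants follow the parent acid chain (C1 lactone carbonyl, C3 and C6 the two peroxide carbons, C4 the lactone C–O carbon, C7–C22 the side chain). The amine-catalysed peroxidation is assumed to accept 2-methoxyprop-2-yl hydroperoxide and to follow the facial sense of the analogous amine-catalysed epoxidation.

Step 1
Reactants: 1 dec-9-yn-1-ol
Product: 2 (E)-10-iododec-9-en-1-ol
Conditions: Cp2Zr(H)Cl (2.2 equiv), THF, rt; then I2, 0 °C
Reagents that add atoms: iodine (II)
Why: Hydrozirconation of the terminal alkyne is syn with zirconium on the terminal carbon, and iodinolysis with retention should give the (E)-iodoalkene (hydrozirconation–iodination); the extra equivalent covers the free hydroxyl.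

Step 2
Reactants: 2 (E)-10-iododec-9-en-1-ol
Product: 3 (E)-10-iododec-9-enal
Conditions: TEMPO (cat.), PhI(OAc)2, CH2Cl2, rt
Reagents that add atoms: none
Why: The oxoammonium oxidation of a primary alcohol stops at the aldehyde and leaves the iodoalkene untouched (TEMPO oxidation).

Step 3
Reactants: 3 (E)-10-iododec-9-enal
Product: 4 ethyl (2E,11E)-12-iodo-2-methyldodeca-2,11-dienoate
Conditions: Ph3P=C(CH3)CO2Et, CH2Cl2, rt
Reagents that add atoms: ethyl 2-(triphenylphosphoranylidene)propanoate (CCOC(=O)C(C)=P(c1ccccc1)(c1ccccc1)c1ccccc1)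
Why: The stabilised α-methyl ylide should give the (E)-trisubstituted enoate (Wittig olefination), which fixes the later C6=C7 geometry.

Step 4
Reactants: 4 ethyl (2E,11E)-12-iodo-2-methyldodeca-2,11-dienoate
Product: 5 (2E,11E)-12-iodo-2-methyldodeca-2,11-dien-1-ol
Conditions: iBu2AlH (2.2 equiv), CH2Cl2, −78 °C
Reagents that add atoms: none
Why: The aluminium hydride reduces the conjugated ester 1,2 to the allylic alcohol without touching the iodoalkene (hydride reduction).

Step 5
Reactants: 5 (2E,11E)-12-iodo-2-methyldodeca-2,11-dien-1-ol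
Product: 6 (2E,11E)-1-bromo-12-iodo-2-methyldodeca-2,11-diene
Conditions: CBr4, PPh3, CH2Cl2, 0 °C
Reagents that add atoms: tetrabromomethane (BrC(Br)(Br)Br)
Why: The Appel reaction converts the primary allylic alcohol into the bromide under neutral conditions without allylic transposition or loss of alkene geometry.

Step 6
Reactants: 7 (R)-lactic acid
Product: 8 (2R,5R)-2-tert-butyl-5-methyl-1,3-dioxolan-4-one
Conditions: pivalaldehyde, TsOH (cat.), H2SO4 (cat.), pentane, reflux with water removal; crystallisation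
Reagents that add atoms: pivalaldehyde (CC(C)(C)C=O)
Why: Acid-catalysed acetalisation of the hydroxy acid gives mainly the cis-dioxolanone, which crystallises (dioxolanone formation for self-regeneration of the stereocentre).

Step 7
Reactants: 8 (2R,5R)-2-tert-butyl-5-methyl-1,3-dioxolan-4-one; 6 (2E,11E)-1-bromo-12-iodo-2-methyldodeca-2,11-diene
Product: 9 (2R,5S)-2-tert-butyl-5-[(2E,11E)-12-iodo-2-methyldodeca-2,11-dien-1-yl]-5-methyl-1,3-dioxolan-4-one
Conditions: lithium diisopropylamide, THF, −78 °C; then 6, −78 to −30 °C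
Reagents that add atoms: none
Why: The lithium enolate is alkylated by the allylic bromide anti to the tert-butyl group, so the arm takes the place of the former hydrogen and the future C4 is set as S (diastereoselective enolate alkylation with self-regeneration of the stereocentre).

Step 8
Reactants: 9 (2R,5S)-2-tert-butyl-5-[(2E,11E)-12-iodo-2-methyldodeca-2,11-dien-1-yl]-5-methyl-1,3-dioxolan-4-one
Product: 10 (2R,5S)-2-tert-butyl-5-[(2E,11E)-12-iodo-2-methyldodeca-2,11-dien-1-yl]-5-methyl-1,3-dioxolan-4-ol (hemiacetal epimers)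
Conditions: iBu2AlH (1.1 equiv), CH2Cl2, −78 °C
Reagents that add atoms: none
Why: At low temperature the acylal-type lactone is reduced only to the hemiacetal, a masked α-hydroxy aldehyde (partial hydride reduction of a lactone).

Step 9
Reactants: 10 (2R,5S)-2-tert-butyl-5-[(2E,11E)-12-iodo-2-methyldodeca-2,11-dien-1-yl]-5-methyl-1,3-dioxolan-4-ol
Product: 11 (2E,4S,6E,15E)-4-hydroxy-16-iodo-4,6-dimethylhexadeca-2,6,15-trienal
Conditions: Ph3P=CHCHO (2.5 equiv), toluene, 80 °C
Reagents that add atoms: (triphenylphosphoranylidene)acetaldehyde (O=CC=P(c1ccccc1)(c1ccccc1)c1ccccc1)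
Why: The hemiacetal opens to the aldehyde, which the stabilised formyl ylide olefinates (E)-selectively while pivalaldehyde is lost from the tertiary oxygen (Wittig olefination of a lactol-type masked aldehyde).

Step 10
Reactants: 12 2,3-dimethylbut-2-ene
Product: 13 2-methoxyprop-2-yl hydroperoxide
Conditions: O3, MeOH–CH2Cl2, −78 °C
Reagents that add atoms: ozone ([O-][O+]=O); methanol (CO)
Why: Ozonolysis in methanol traps the carbonyl oxide as the α-methoxy hydroperoxide, a hydroperoxide carrying an acid-labile ketal mask (ozonolysis with solvent capture).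

Step 11
Reactants: 11 (2E,4S,6E,15E)-4-hydroxy-16-iodo-4,6-dimethylhexadeca-2,6,15-trienal; 13 2-methoxyprop-2-yl hydroperoxide
Product: 15 (4S,5S)-5-[(2E,11E)-12-iodo-2-methyldodeca-2,11-dien-1-yl]-4-[(2-methoxypropan-2-yl)peroxy]-5-methyloxolan-2-ol (lactol; anomer mixture), via β-peroxy aldehyde 14 (not isolated)
Conditions: (S)-2-{bis[3,5-bis(trifluoromethyl)phenyl](trimethylsilyloxy)methyl}pyrrolidine (20 mol%), 13 (3 equiv), toluene, 0 °C to rt
Reagents that add atoms: none
Why: Iminium activation by the chiral secondary amine lets the hydroperoxide add to C3 from the face left open by the diaryl(silyloxy)methyl group, which should set C3 as S under catalyst control, and the C4 hydroxyl then traps the aldehyde as the lactol (organocatalytic asymmetric conjugate peroxidation of an enal).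

Step 12
Reactants: 15 (4S,5S)-5-[(2E,11E)-12-iodo-2-methyldodeca-2,11-dien-1-yl]-4-[(2-methoxypropan-2-yl)peroxy]-5-methyloxolan-2-ol
Product: 16 (4S,5S)-5-[(2E,11E)-12-iodo-2-methyldodeca-2,11-dien-1-yl]-4-[(2-methoxypropan-2-yl)peroxy]-5-methyloxolan-2-one
Conditions: nPr4N[RuO4] (5 mol%), N-methylmorpholine N-oxide, 4 Å molecular sieves, CH2Cl2, rt
Reagents that add atoms: none
Why: Catalytic perruthenate oxidises lactols to lactones under neutral conditions that should leave the peroxyketal and the iodoalkene intact (Ley–Griffith oxidation).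

Step 13
Reactants: 16 (4S,5S)-5-[(2E,11E)-12-iodo-2-methyldodeca-2,11-dien-1-yl]-4-[(2-methoxypropan-2-yl)peroxy]-5-methyloxolan-2-one
Product: 17 (4S,5S)-4-hydroperoxy-5-[(2E,11E)-12-iodo-2-methyldodeca-2,11-dien-1-yl]-5-methyloxolan-2-one
Conditions: AcOH–THF–H2O (4:2:1), rt
Reagents that add atoms: none
Why: Mild aqueous acid hydrolyses the peroxyketal to the free hydroperoxide without opening the lactone (ketal hydrolysis).

Step 14
Reactants: 17 (4S,5S)-4-hydroperoxy-5-[(2E,11E)-12-iodo-2-methyldodeca-2,11-dien-1-yl]-5-methyloxolan-2-one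
Product: 19 (3S,4aS,7aS)-3-[(9E)-10-iododec-9-en-1-yl]-3,4a-dimethyl-3,4,4a,7a-tetrahydrofuro[3,2-c][1,2]dioxin-6(7H)-one (cis-fused peroxylactone; 3S,4S,6S in chain locants), via C7-acetoxymercurio dioxane 18 (not isolated)
Conditions: Hg(OAc)2 (1.1 equiv), HClO4 (cat.), CH2Cl2, 0 °C; then NaBH4, THF–H2O, −20 °C
Reagents that add atoms: none
Why: Hg(OAc)2 reversibly forms a mercurinium ion on the electron-rich trisubstituted C6=C7 alkene and the terminal oxygen of the C3 hydroperoxide opens it anti at the tertiary carbon C6, forming the O–C6 bond; NaBH4 then replaces C7–Hg by C7–H through a short-lived C7 radical that the mercury hydride chain carrier should capture before it attacks the O–O bond. The closest known reaction type is the cycloperoxymercuration–hydridodemercuration of alkenyl hydroperoxides to 3-alkyl-1,2-dioxanes. The 1,2-dioxane ring closes in the 6-exo-trig mode, and Markovnikov and exo preferences both direct oxygen to C6 and not to C7. The new stereocentre C6 is controlled by C3 and C4 through a chair transition state: the cis-fused lactone holds O4 axial and the C4 methyl equatorial, the bulky mercury-bearing C7 takes the equatorial position and the C6 methyl the axial one syn to O4, which is the 6S arrangement, whereas the competing chairs put C7 or a methyl group into a 1,3-diaxial clash. The step also needs chemoselectivity for the trisubstituted alkene over the iodoalkene, which its higher nucleophilicity and the intramolecular delivery should secure, and the cis ring fusion is automatic because only the cis hydroperoxide can reach C6.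

Step 15
Reactants: 20 (E)-pent-2-enal
Product: 21 2-[(1E,3E)-hexa-1,3-dien-1-yl]-4,4,5,5-tetramethyl-1,3,2-dioxaborolane
Conditions: Cl2CHB(pin), CrCl2 (8 equiv), LiI, THF, rt
Reagents that add atoms: 2-(dichloromethyl)-4,4,5,5-tetramethyl-1,3,2-dioxaborolane (ClC(Cl)B1OC(C)(C)C(C)(C)O1)
Why: The geminal dichromium species adds to the aldehyde and eliminates to the (E)-alkenylboronate, so the (1E,3E)-diene should result (Takai–Utimoto boryl olefination).

Step 16
Reactants: 19 (3S,4aS,7aS)-3-[(9E)-10-iododec-9-en-1-yl]-3,4a-dimethyl-3,4,4a,7a-tetrahydrofuro[3,2-c][1,2]dioxin-6(7H)-one; 21 2-[(1E,3E)-hexa-1,3-dien-1-yl]-4,4,5,5-tetramethyl-1,3,2-dioxaborolane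
Product: 22 (3S,4aS,7aS)-3-[(9E,11E,13E)-hexadeca-9,11,13-trien-1-yl]-3,4a-dimethyl-3,4,4a,7a-tetrahydrofuro[3,2-c][1,2]dioxin-6(7H)-one (target)
Conditions: PdCl2(dppf) (5 mol%), K3PO4 (aq), THF, rt, degassed, dark
Reagents that add atoms: none
Why: Suzuki–Miyaura coupling of the (E)-iodoalkene with the (E,E)-dienylboronate proceeds with retention at both partners to give the (E,E,E)-triene, and a dialkyl peroxide of this type should tolerate zerovalent palladium at room temperature.

**Compound list**

1 | dec-9-yn-1-ol | OCCCCCCCCC#C | starting material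
2 | (E)-10-iododec-9-en-1-ol | OCCCCCCCC/C=C/I | intermediate
3 | (E)-10-iododec-9-enal | O=CCCCCCCC/C=C/I | intermediate
4 | ethyl (2E,11E)-12-iodo-2-methyldodeca-2,11-dienoate | CCOC(=O)/C(C)=C/CCCCCCC/C=C/I | intermediate
5 | (2E,11E)-12-iodo-2-methyldodeca-2,11-dien-1-ol | OC/C(C)=C/CCCCCCC/C=C/I | intermediate
6 | (2E,11E)-1-bromo-12-iodo-2-methyldodeca-2,11-diene | BrC/C(C)=C/CCCCCCC/C=C/I | intermediate
7 | (R)-lactic acid | C[C@@H](O)C(=O)O | starting material
8 | (2R,5R)-2-tert-butyl-5-methyl-1,3-dioxolan-4-one | C[C@H]1O[C@@H](C(C)(C)C)OC1=O | intermediate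
9 | (2R,5S)-2-tert-butyl-5-[(2E,11E)-12-iodo-2-methyldodeca-2,11-dien-1-yl]-5-methyl-1,3-dioxolan-4-one | C[C@@]1(C/C(C)=C/CCCCCCC/C=C/I)O[C@@H](C(C)(C)C)OC1=O | intermediate
10 | (2R,5S)-2-tert-butyl-5-[(2E,11E)-12-iodo-2-methyldodeca-2,11-dien-1-yl]-5-methyl-1,3-dioxolan-4-ol | C[C@@]1(C/C(C)=C/CCCCCCC/C=C/I)O[C@@H](C(C)(C)C)OC1O | intermediate
11 | (2E,4S,6E,15E)-4-hydroxy-16-iodo-4,6-dimethylhexadeca-2,6,15-trienal | C[C@@](/C=C/C=O)(C/C(C)=C/CCCCCCC/C=C/I)O | intermediate
12 | 2,3-dimethylbut-2-ene | CC(C)=C(C)C | starting material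
13 | 2-methoxyprop-2-yl hydroperoxide | COC(C)(C)OO | intermediate
14 | (3S,4S,6E,15E)-4-hydroxy-16-iodo-3-[(2-methoxypropan-2-yl)peroxy]-4,6-dimethylhexadeca-6,15-dienal (not isolated) | O=CC[C@H](OOC(C)(C)OC)[C@@](C)(O)C/C(C)=C/CCCCCCC/C=C/I | intermediate
15 | (4S,5S)-5-[(2E,11E)-12-iodo-2-methyldodeca-2,11-dien-1-yl]-4-[(2-methoxypropan-2-yl)peroxy]-5-methyloxolan-2-ol | OC1C[C@H](OOC(C)(C)OC)[C@](C)(C/C(C)=C/CCCCCCC/C=C/I)O1 | intermediate
16 | (4S,5S)-5-[(2E,11E)-12-iodo-2-methyldodeca-2,11-dien-1-yl]-4-[(2-methoxypropan-2-yl)peroxy]-5-methyloxolan-2-one | O=C1C[C@H](OOC(C)(C)OC)[C@](C)(C/C(C)=C/CCCCCCC/C=C/I)O1 | intermediate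
17 | (4S,5S)-4-hydroperoxy-5-[(2E,11E)-12-iodo-2-methyldodeca-2,11-dien-1-yl]-5-methyloxolan-2-one | O=C1C[C@H](OO)[C@](C)(C/C(C)=C/CCCCCCC/C=C/I)O1 | intermediate
18 | C7-acetoxymercurio derivative of 19 (anti adduct, 7S; C6 arranged as in 19; not isolated) | I/C=C/CCCCCCC[C@H]([Hg]OC(C)=O)[C@@]1(C)C[C@]2(C)OC(=O)C[C@@H]2OO1 | intermediate
19 | (3S,4aS,7aS)-3-[(9E)-10-iododec-9-en-1-yl]-3,4a-dimethyl-3,4,4a,7a-tetrahydrofuro[3,2-c][1,2]dioxin-6(7H)-one | I/C=C/CCCCCCCC[C@@]1(C)C[C@]2(C)OC(=O)C[C@@H]2OO1 | intermediate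
20 | (E)-pent-2-enal | CC/C=C/C=O | starting material
21 | 2-[(1E,3E)-hexa-1,3-dien-1-yl]-4,4,5,5-tetramethyl-1,3,2-dioxaborolane | CC/C=C/C=C/B1OC(C)(C)C(C)(C)O1 | intermediate
22 | (3S,4aS,7aS)-3-[(9E,11E,13E)-hexadeca-9,11,13-trien-1-yl]-3,4a-dimethyl-3,4,4a,7a-tetrahydrofuro[3,2-c][1,2]dioxin-6(7H)-one | CC/C=C/C=C/C=C/CCCCCCCC[C@@]1(C)C[C@]2(C)OC(=O)C[C@@H]2OO1 | target

Total step count: 16
Longest linear sequence: 13 steps (steps 1–5, 7–9, 11–14, 16)

**Steps most likely to fail**

1. Step 14 (key step). The mercurinium opening may discriminate poorly between the two chairs, giving the C6 epimer, and the C7 radical formed on demercuration may fragment onto the O–O bond to give an epoxide. The fallback sets out from 16 and comes back at 19, carrying the C6 configuration into the ring closure as a preformed epoxide.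
   - Shi epoxidation of 16 with the L-fructose-derived ketone (Oxone, K2CO3 buffer, MeCN–dimethoxymethane, 0 °C) should give the (6S,7S)-epoxide F4.
   - Aqueous acetic acid, then catalytic camphorsulfonic acid in CH2Cl2, frees the hydroperoxy epoxide F5. It should open the epoxide 6-exo-tet at the tertiary carbon C6 with inversion to give the 7-hydroxy dioxane F6.
   - Dehydration with Martin sulfurane can only run towards C8 and gives the C7=C8 alkene F7.
   - Diimide (2-nitrobenzenesulfonyl hydrazide, Et3N, CH2Cl2) saturates F7 to 19 without touching the peroxide or the iodoalkene.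

2. Step 11. Iminium formation and conjugate addition next to the quaternary C4 may be slow, the neighbouring stereocentre may erode catalyst control at C3, and the enamine may close to an epoxide. The fallback sets out from 10 and comes back at 17.
   - Still–Gennari olefination of 10 (methyl bis(2,2,2-trifluoroethyl)phosphonoacetate, KN(SiMe3)2, 18-crown-6, THF, −78 °C) gives the (Z)-hydroxy enoate F1, which lactonises to the butenolide F2.
   - Base-mediated conjugate addition of hydrogen peroxide (urea–H2O2, Et2NH cat., CF3CH2OH) gives 17 together with its C3 epimer F3.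
   - Only 17 can cyclise in step 14; F3 is separated and returned to F2 by Et3N-induced loss of hydrogen peroxide.

3. Step 16. Phosphine or zerovalent palladium may reduce the O–O bond, aqueous base may open the β-peroxy lactone by retro-conjugate addition, and the triene may isomerise. The fallback sets out from 20 and comes back at 22 with a neutral, base-free and phosphine-free tin coupling.
   - Ohira–Bestmann homologation of 20 (dimethyl (1-diazo-2-oxopropyl)phosphonate, K2CO3, MeOH) gives (E)-hex-3-en-1-yne F8.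
   - Hydrostannation catalysed by PdCl2(PPh3)2 with Bu3SnH gives tributyl[(1E,3E)-hexa-1,3-dien-1-yl]stannane F9.
   - Stille coupling of F9 with 19 (PdCl2(MeCN)2, DMF, rt, dark) gives 22.

**Further compounds**

F1 | step 11 | methyl (2Z,4S,6E,15E)-4-hydroxy-16-iodo-4,6-dimethylhexadeca-2,6,15-trienoate | COC(=O)/C=C\[C@@](C)(O)C/C(C)=C/CCCCCCC/C=C/I
F2 | step 11 | (5S)-5-[(2E,11E)-12-iodo-2-methyldodeca-2,11-dien-1-yl]-5-methylfuran-2(5H)-one | O=C1C=C[C@](C)(C/C(C)=C/CCCCCCC/C=C/I)O1
F3 | step 11 | (4R,5S)-4-hydroperoxy-5-[(2E,11E)-12-iodo-2-methyldodeca-2,11-dien-1-yl]-5-methyloxolan-2-one | O=C1C[C@@H](OO)[C@](C)(C/C(C)=C/CCCCCCC/C=C/I)O1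
F4 | step 14 | (4S,5S)-5-{[(2S,3S)-3-[(8E)-9-iodonon-8-en-1-yl]-2-methyloxiran-2-yl]methyl}-4-[(2-methoxypropan-2-yl)peroxy]-5-methyloxolan-2-one | O=C1C[C@H](OOC(C)(C)OC)[C@](C)(C[C@]2(C)O[C@H]2CCCCCCC/C=C/I)O1
F5 | step 14 | (4S,5S)-4-hydroperoxy-5-{[(2S,3S)-3-[(8E)-9-iodonon-8-en-1-yl]-2-methyloxiran-2-yl]methyl}-5-methyloxolan-2-one | O=C1C[C@H](OO)[C@](C)(C[C@]2(C)O[C@H]2CCCCCCC/C=C/I)O1
F6 | step 14 | 7-hydroxy derivative of 19 (7S; C6 arranged as in 19) | I/C=C/CCCCCCC[C@H](O)[C@@]1(C)C[C@]2(C)OC(=O)C[C@@H]2OO1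
F7 | step 14 | 7,8-didehydro derivative of 19 (C6 arranged as in 19) | I/C=C/CCCCCCC=C[C@@]1(C)C[C@]2(C)OC(=O)C[C@@H]2OO1
F8 | step 16 | (E)-hex-3-en-1-yne | CC/C=C/C#C
F9 | step 16 | tributyl[(1E,3E)-hexa-1,3-dien-1-yl]stannane | CC/C=C/C=C/[Sn](CCCC)(CCCC)CCCC
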